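**Retrosynthetic overview**

1. Core numbering (6-oxabicyclo[3.2.1]octane): C1 (quaternary, CH3), C2 (CHOH), C3, C4, C5 (CH3, ether carbon), O6, C7H2, C8 (side chain). The aryl ether is cut last (Mitsunobu reaction with umbelliferone), and the C2 alcohol goes back to the C2 ketone.
2. Key disconnection: C3–C4 together with C5–O6, back to an acyclic silyl enol ether. The C3 radical (α to C2=O) adds to C4 of a C5 isopropenyl group, which closes the carbocycle first; the C5 cation is then captured by the C7 oxygen, which closes the tetrahydrofuran second, in the same operation.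
3. Enabling feature: in the ring C1–C2–C3–C4–C5–C8, C3 lies α to the C2 oxygen function, C4 is the CH2 of a C5(CH3)(O) unit, and the O6–C7 bridge spans C1 and C5 in a 1,3-diaxial way, so C5 needs no control of its own.
4. The C1/C8 dyad and the isopropenyl group come from one auxiliary-controlled Carroll rearrangement (C1–C8 bond) of a 2-methylacetoacetate ester of an (E)-8-hydroxygeraniol derivative; reduction of the carboxylate gives C7.
5. Building blocks: geraniol, ethyl 2-methylacetoacetate, SAMP or RAMP, umbelliferone.

Key step: step 8

Assumption: the auxiliary enantiomer for facial control in the chelated aza-enolate of step 5 is chosen to give the (3R,4S) series of 11; the relative configuration does not depend on this.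

**Step 1**
Reactants: 1 geraniol
Product: 2 geranyl tert-butyldiphenylsilyl ether
Conditions: TBDPSCl, imidazole, DMF, 0 °C to rt
Reagents that add atoms: tert-butyl(chloro)diphenylsilane, CC(C)(C)[Si](Cl)(c1ccccc1)c1ccccc1
Why: O-silylation of a primary allylic alcohol gives an ether that should survive LiN(iPr)2, LiAlH4, oxalic acid and the cerium oxidant.

**Step 2**
Reactants: 2 geranyl tert-butyldiphenylsilyl ether
Product: 3 (2E,6E)-8-silyloxy-2,6-dimethylocta-2,6-dien-1-ol
Conditions: SeO2 (0.3 equiv), t-BuOOH, salicylic acid (cat.), CH2Cl2, 0 °C to rt, stopped at partial conversion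
Reagents that add atoms: tert-butyl hydroperoxide, CC(C)(C)OO (terminal oxygen source); selenium dioxide, O=[Se]=O (transfers the oxygen, substoichiometric)
Why: Riley-type allylic oxidation (ene reaction, then [2,3]-shift) should attack the (E)-methyl group of the more electron-rich distal alkene and give the (E)-allylic alcohol.

**Step 3**
Reactants: 3 (2E,6E)-8-silyloxy-2,6-dimethylocta-2,6-dien-1-ol; 4 ethyl 2-methyl-3-oxobutanoate
Product: 5 allylic 2-methyl-3-oxobutanoate
Conditions: DMAP (0.3 equiv), toluene, reflux, 4 Å molecular sieves (removal of EtOH)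
Reagents that add atoms: none
Why: DMAP-mediated transesterification of an enolizable β-keto ester through its acylketene; the configuration of the α-carbon is irrelevant because it is deprotonated in step 5.

**Step 4**
Reactants: 5 allylic 2-methyl-3-oxobutanoate; 6 SAMP or RAMP, 1-amino-2-(methoxymethyl)pyrrolidine of the appropriate handedness
Product: 7 SAMP/RAMP hydrazone of keto ester 5
Conditions: cyclohexane, TsOH (cat.), 4 Å molecular sieves, rt to 50 °C
Reagents that add atoms: none
Why: Hydrazone condensation at the ketone carbonyl only; the second nitrogen is tertiary, so no pyrazolone can form.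

**Step 5**
Reactants: 7 SAMP/RAMP hydrazone of keto ester 5
Product: 10 β-hydroxy SAMP/RAMP hydrazone, via lithium aza-enolate 8 (not isolated), via lithium carboxylate 9 (not isolated)
Conditions: LiN(iPr)2 (1.2 equiv), THF, −78 °C to rt; then LiAlH4, 0 °C to rt; aqueous Rochelle-salt work-up
Reagents that add atoms: none
Why: Aza-enolate Carroll rearrangement, a [3,3]-sigmatropic shift of the O-allyl ketene acetal 8 through a chair in which lithium chelation holds the hydrazone carbon cis to O–Li and the (E)-alkene places the chain equatorial, should fix the relative configuration of the quaternary and tertiary carbons while the auxiliary differentiates the enolate faces; LiAlH4 then reduces the α-quaternary carboxylate 9 before it can decarboxylate.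

**Step 6**
Reactants: 10 β-hydroxy SAMP/RAMP hydrazone
Product: 11 (3R,4S)-β-hydroxy ketone
Conditions: saturated aqueous oxalic acid, Et2O, rt, vigorous stirring
Reagents that add atoms: water, O
Why: Mild two-phase acid hydrolysis of the hydrazone should release the ketone without epimerization, since C3 is quaternary, and allows recovery of the auxiliary.

**Step 7**
Reactants: 11 (3R,4S)-β-hydroxy ketone
Product: 12 bis(trimethylsilyl) derivative (silyl enol ether and silyl ether)
Conditions: TMSOTf (2.5 equiv), Et3N (3 equiv), CH2Cl2, −78 to 0 °C; non-aqueous work-up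
Reagents that add atoms: trimethylsilyl trifluoromethanesulfonate, C[Si](C)(C)OS(=O)(=O)C(F)(F)F
Why: Soft enolization and silylation; the ketone can enolize only toward its methyl group because the other α-carbon is quaternary, and the primary hydroxyl is silylated at the same time.

**Step 8**
Reactants: 12 bis(trimethylsilyl) derivative
Product: 14 bicyclic keto ether, via ring carbocation 13 (not isolated)
Conditions: (NH4)2Ce(NO3)6 (2.2 equiv, slow addition), NaHCO3, MeCN, −20 to 0 °C, high dilution
Reagents that add atoms: none
Why: Proposed new method: one-electron oxidation of the silyl enol ether, the most easily oxidized π-system of 12, by tetravalent cerium should give after loss of the silyl group the C3 radical α to the C2 ketone, which adds in a 6-endo-trig mode to the unsubstituted terminus C4 of the isopropenyl group; a second oxidation turns the tertiary C5 radical into carbocation 13, which the C7 silyl ether oxygen captures with loss of the second silyl group, a five-membered ring closure across the 1,3-diaxial positions C1 and C5. The closest known reaction type is the oxidative cyclization of unsaturated silyl enol ethers with (NH4)2Ce(NO3)6 or Cu(OTf)2 that ends in capture of the ring cation by an arene; capture by a tethered oxygen is the new element and has its counterpart in radical–polar crossover carboetherifications of alkenes. The 6-endo mode is secured over 5-exo by the carbonyl carbon inside the forming ring and by the 1,1-disubstituted alkene, whose attack at C4 gives a tertiary radical. C5 is the only new stereocentre and is set by the tether: O6 can reach the planar cation only from the face of the axial C7 arm on C1, so the C5 configuration follows from C1, while C1 and C8 are carried unchanged from 11 with the side chain equatorial in the chair. The needed chemoselectivity, ring closure before the remote side-chain alkene or a nitrate ligand intercepts the intermediates, should be helped by high dilution, slow addition of the oxidant and the deactivating allylic silyloxy group.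

**Step 9**
Reactants: 14 bicyclic keto ether
Product: 15 bicyclic (2R)-alcohol
Conditions: NaBH4, MeOH, −20 to 0 °C
Reagents that add atoms: none
Why: Hydride reduction of the ring ketone; axial attack from the face of the C8 bridge, away from the axial C7 arm on the neighbouring quaternary C1, should give the equatorial (2R)-alcohol.

**Step 10**
Reactants: 15 bicyclic (2R)-alcohol
Product: 16 diol
Conditions: Bu4NF, THF, rt
Reagents that add atoms: none
Why: Fluoride-induced cleavage of the silyl ether; no ketone remains that could undergo base-induced cleavage.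

**Step 11**
Reactants: 16 diol; 17 umbelliferone (7-hydroxycoumarin)
Product: 18 target CNP0178104.1
Conditions: PPh3, DIAD, THF, 0 °C to rt
Reagents that add atoms: none
Why: Mitsunobu etherification of the acidic phenol should occur at the primary allylic alcohol only, because the secondary alcohol next to the quaternary C1 is too hindered to form or displace an oxyphosphonium ion; no stereocentre is touched.

**Compound list**

1 | geraniol, (2E)-3,7-dimethylocta-2,6-dien-1-ol | CC(C)=CCC/C(C)=C/CO | starting material
2 | tert-butyl{[(2E)-3,7-dimethylocta-2,6-dien-1-yl]oxy}diphenylsilane | CC(C)=CCC/C(C)=C/CO[Si](c1ccccc1)(c1ccccc1)C(C)(C)C | intermediate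
3 | (2E,6E)-8-[(tert-butyldiphenylsilyl)oxy]-2,6-dimethylocta-2,6-dien-1-ol | OC/C(C)=C/CC/C(C)=C/CO[Si](c1ccccc1)(c1ccccc1)C(C)(C)C | intermediate
4 | ethyl 2-methyl-3-oxobutanoate (racemic) | CCOC(=O)C(C)C(C)=O | starting material
5 | (2E,6E)-8-[(tert-butyldiphenylsilyl)oxy]-2,6-dimethylocta-2,6-dien-1-yl 2-methyl-3-oxobutanoate (both configurations at the α-carbon) | CC(=O)C(C)C(=O)OC/C(C)=C/CC/C(C)=C/CO[Si](c1ccccc1)(c1ccccc1)C(C)(C)C | intermediate
6 | SAMP or RAMP, 2-(methoxymethyl)pyrrolidin-1-amine (auxiliary stereocentre left unspecified in all SMILES) | COCC1CCCN1N | starting material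
7 | SAMP/RAMP hydrazone of 5 at the ketone carbonyl (C=N geometry and α-carbon not defined) | CC(=NN1CCCC1COC)C(C)C(=O)OC/C(C)=C/CC/C(C)=C/CO[Si](c1ccccc1)(c1ccccc1)C(C)(C)C | intermediate
8 | lithium aza-enolate of 7, an O-lithio O-allyl ketene acetal with the hydrazone carbon cis to O–Li | [Li]O/C(OC/C(C)=C/CC/C(C)=C/CO[Si](c1ccccc1)(c1ccccc1)C(C)(C)C)=C(/C)C(C)=NN1CCCC1COC | intermediate
9 | lithium carboxylate from the rearrangement: α-methyl α-(hydrazonoethyl) carboxylate with the neighbouring CH carrying isopropenyl and the side chain, configured as in 11 | CC(=NN1CCCC1COC)[C@@](C)(C(=O)O[Li])[C@H](C(C)=C)CC/C(C)=C/CO[Si](c1ccccc1)(c1ccccc1)C(C)(C)C | intermediate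
10 | SAMP/RAMP hydrazone of 11 (β-hydroxy hydrazone, C3 and C4 arranged as in 11) | CC(=NN1CCCC1COC)[C@@](C)(CO)[C@H](C(C)=C)CC/C(C)=C/CO[Si](c1ccccc1)(c1ccccc1)C(C)(C)C | intermediate
11 | (3R,4S,7E)-9-[(tert-butyldiphenylsilyl)oxy]-3-(hydroxymethyl)-3,7-dimethyl-4-(prop-1-en-2-yl)non-7-en-2-one | CC(=O)[C@@](C)(CO)[C@H](C(C)=C)CC/C(C)=C/CO[Si](c1ccccc1)(c1ccccc1)C(C)(C)C | intermediate
12 | bis(trimethylsilyl) derivative of 11: 2-(trimethylsilyloxy)-1-ene silyl enol ether with the C3 CH2OSiMe3 group, (3R,4S,7E) | C=C(O[Si](C)(C)C)[C@@](C)(CO[Si](C)(C)C)[C@H](C(C)=C)CC/C(C)=C/CO[Si](c1ccccc1)(c1ccccc1)C(C)(C)C | intermediate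
13 | tertiary cyclohexyl cation: 4-oxocyclohexyl cation with the cationic carbon bearing CH3, flanked by the CH carrying the side chain and the quaternary carbon carrying CH3 and CH2OSiMe3 | C/C(=C\CO[Si](c1ccccc1)(c1ccccc1)C(C)(C)C)CC[C@H]1[C+](C)CCC(=O)[C@@]1(C)CO[Si](C)(C)C | intermediate
14 | (1R,5S,8R)-8-[(3E)-5-[(tert-butyldiphenylsilyl)oxy]-3-methylpent-3-en-1-yl]-1,5-dimethyl-6-oxabicyclo[3.2.1]octan-2-one | C/C(=C\CO[Si](c1ccccc1)(c1ccccc1)C(C)(C)C)CC[C@@H]1[C@]2(C)CO[C@@]1(C)CCC2=O | intermediate
15 | (1R,2R,5S,8R)-8-[(3E)-5-[(tert-butyldiphenylsilyl)oxy]-3-methylpent-3-en-1-yl]-1,5-dimethyl-6-oxabicyclo[3.2.1]octan-2-ol | C/C(=C\CO[Si](c1ccccc1)(c1ccccc1)C(C)(C)C)CC[C@@H]1[C@]2(C)CO[C@@]1(C)CC[C@H]2O | intermediate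
16 | (1R,2R,5S,8R)-8-[(3E)-5-hydroxy-3-methylpent-3-en-1-yl]-1,5-dimethyl-6-oxabicyclo[3.2.1]octan-2-ol | C/C(=C\CO)CC[C@@H]1[C@]2(C)CO[C@@]1(C)CC[C@H]2O | intermediate
17 | umbelliferone, 7-hydroxy-2H-chromen-2-one | Oc1ccc2ccc(=O)oc2c1 | starting material
18 | 7-{[(2E)-5-[(1R,2R,5S,8R)-2-hydroxy-1,5-dimethyl-6-oxabicyclo[3.2.1]octan-8-yl]-3-methylpent-2-en-1-yl]oxy}-2H-chromen-2-one | C/C(=C\COc1ccc2ccc(=O)oc2c1)CC[C@@H]1[C@]2(C)CO[C@@]1(C)CC[C@H]2O | target

**Step count and risks**

Total steps: 11. Longest linear sequence: 11 steps (from geraniol 1).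

Most likely to fail:

1. Step 8 (proposed new method). The C3 radical or the ring cation may be intercepted before both rings have closed: nitrate transfer to the radical, loss of a proton from the cation to give ring alkenes, attack by the side-chain alkene, or simple desilylation of the enol ether without oxidation. The fallback uses known chemistry, sets out from 11 and returns to 14. Hydroxyl-directed epoxidation of the isopropenyl group (VO(acac)2, t-BuOOH, CH2Cl2), followed by acid-promoted 5-exo opening of the epoxide at its tertiary carbon by the primary hydroxyl (AcOH), should give the 2-(hydroxymethyl)tetrahydrofuran F1; only the epimer with CH2OH cis to the acetyl group is carried on. Dess–Martin oxidation gives the keto aldehyde F2, whose aldehyde cannot enolize. Intramolecular aldol condensation (KOH, MeOH) then closes the same C3–C4 bond and gives the bicyclic enone F3. Conjugate reduction with [(Ph3P)CuH]6 in wet toluene leaves the side-chain alkene untouched and gives 14.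

2. Step 5. The auxiliary may discriminate the two enolate faces poorly, or the rearranged carboxylate may decarboxylate before it is reduced. The fallback separates relative from absolute control, sets out from 5 and returns to 11. Condensation of 5 with N,N-dimethylhydrazine gives the dimethylhydrazone F4. The same anionic Carroll rearrangement and LiAlH4 reduction should give the racemic hydroxy hydrazone F5 with the chair-controlled relative configuration. Esterification with (S)-2-methoxy-2-phenylacetic acid (DCC, DMAP) and chromatographic separation of the diastereomers gives the ester F6. Methanolysis (K2CO3, MeOH), carried out while the ketone is still masked so that no retro-aldol cleavage can occur, gives the enantiopure hydroxy dimethylhydrazone F7. Hydrolysis with aqueous oxalic acid gives 11.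

3. Step 6. Hydrolysis of the hindered hydrazone next to the quaternary carbon may be slow, and long exposure to acid may cost the allylic silyl ether or cleave the β-hydroxy ketone by a retro-aldol reaction. The fallback sets out from 10 and returns to 11. N-Methylation of the pyrrolidine nitrogen (MeI, 60 °C) gives the hydrazonium iodide F8, whose activated C=N bond should hydrolyse within minutes in a two-phase mixture of 1 M HCl and pentane at rt to give 11.

**Further compounds**

F1 | step 8 | 2-(hydroxymethyl)tetrahydrofuran from 11: oxolane with C2 (CH3, CH2OH), C3 (H, side chain), C4 (CH3, acetyl), CH2OH cis to acetyl and both trans to the side chain | C/C(=C\CO[Si](c1ccccc1)(c1ccccc1)C(C)(C)C)CC[C@@H]1[C@@](C)(C(C)=O)CO[C@@]1(C)CO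
F2 | step 8 | keto aldehyde: F1 with the CH2OH oxidized to CHO | C/C(=C\CO[Si](c1ccccc1)(c1ccccc1)C(C)(C)C)CC[C@@H]1[C@@](C)(C(C)=O)CO[C@@]1(C)C=O
F3 | step 8 | (1R,5S,8R)-8-[(3E)-5-[(tert-butyldiphenylsilyl)oxy]-3-methylpent-3-en-1-yl]-1,5-dimethyl-6-oxabicyclo[3.2.1]oct-3-en-2-one | C/C(=C\CO[Si](c1ccccc1)(c1ccccc1)C(C)(C)C)CC[C@@H]1[C@]2(C)CO[C@@]1(C)C=CC2=O
F4 | step 5 | N,N-dimethylhydrazone of keto ester 5 | CC(=NN(C)C)C(C)C(=O)OC/C(C)=C/CC/C(C)=C/CO[Si](c1ccccc1)(c1ccccc1)C(C)(C)C
F5 | step 5 | racemic N,N-dimethylhydrazone of the hydroxy ketone, relative configuration as in 11 (one enantiomer drawn) | CC(=NN(C)C)[C@@](C)(CO)[C@H](C(C)=C)CC/C(C)=C/CO[Si](c1ccccc1)(c1ccccc1)C(C)(C)C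
F6 | step 5 | (S)-2-methoxy-2-phenylacetate of the hydroxy dimethylhydrazone, single diastereomer with the configuration of 11 | CC(=NN(C)C)[C@@](C)(COC(=O)[C@@H](OC)c1ccccc1)[C@H](C(C)=C)CC/C(C)=C/CO[Si](c1ccccc1)(c1ccccc1)C(C)(C)C
F7 | step 5 | N,N-dimethylhydrazone of 11, single enantiomer | CC(=NN(C)C)[C@@](C)(CO)[C@H](C(C)=C)CC/C(C)=C/CO[Si](c1ccccc1)(c1ccccc1)C(C)(C)C
F8 | step 6 | N-methyl hydrazonium iodide of 10 (methyl on the pyrrolidine nitrogen) | CC(=N[N+]1(C)CCCC1COC)[C@@](C)(CO)[C@H](C(C)=C)CC/C(C)=C/CO[Si](c1ccccc1)(c1ccccc1)C(C)(C)C.[I-]
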